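**Plan**
- Retrosynthesis: the seven O–CH3 bonds are cut first (global demethylation), then the C5–O bonds of ring A and ring B, both traced back to C–H bonds of one tetraaryl heptamethyl ether.
- Next cuts: the ring B–O–ring C ether bond, the ring A–O–ring B ether bond, the C1–O bond of ring C (traced back to a formyl carbon) and the ring C–ring D biaryl bond.
- Forward: all four benzene rings are bought and none is built. Ring C is brominated and joined to ring D by Suzuki coupling, and its formyl group is turned into a phenol. Rings A and B are joined by a first Ullmann coupling, a second Ullmann coupling links ring B to ring C, the two missing oxygens are added, and the methyl ethers are removed.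
- Enabling feature: in the heptamethyl ether, C5–H of ring A and C5–H of ring B are the only aromatic C–H bonds without an ortho substituent. C2, C4 and C6 of rings A and B each sit next to an oxygen-bearing carbon, and C3–H of ring C and C3–H/C5–H of ring D each lie between two methoxy-bearing carbons.
- Stereochemistry: none to set. The target has no stereocentre, and the biaryl bond is not a stereogenic axis because ring D is symmetric about it.

Key step: step 6

Remark: ring A is the terminal 3,5-dioxygenated phenoxy ring, ring B the central 1,3,5-trioxygenated ring, ring C the pentasubstituted ring and ring D the 2,4,6-trioxygenated phenyl ring. The four aromatic building blocks and all reagents are taken to be commercial.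

**Step 1**
Reactants: 1 2,4,6-trimethoxybenzaldehyde
Product: 2 3-bromo-2,4,6-trimethoxybenzaldehyde
Conditions: NBS (1.05 equiv), MeCN, 0 °C to rt
Reagents that add atoms: N-bromosuccinimide, O=C1CCC(=O)N1Br
Why: Electrophilic aromatic bromination; C3 and C5 of 1 are equivalent and each is activated by three methoxy groups, while the aldehyde and the first bromine slow a second substitution, so one equivalent of NBS should stop at the monobromide.

**Step 2**
Reactants: 2 3-bromo-2,4,6-trimethoxybenzaldehyde; 3 (2,4,6-trimethoxyphenyl)boronic acid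
Product: 4 2,4,6-trimethoxy-3-(2,4,6-trimethoxyphenyl)benzaldehyde
Conditions: 3 (2 equiv), Pd(OAc)2 (5 mol%), SPhos (10 mol%), K3PO4 (3 equiv), toluene/H2O 10:1, 100 °C
Reagents that add atoms: none
Why: Suzuki–Miyaura coupling; the bulky, electron-rich biarylphosphine gives a monoligated zerovalent palladium species that inserts into the flanked C–Br bond and still permits transmetalation and reductive elimination to a biaryl with four small ortho methoxy groups, the twofold charge of 3 offsets its protodeboronation, and the aldehyde is inert.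

**Step 3**
Reactants: 4 2,4,6-trimethoxy-3-(2,4,6-trimethoxyphenyl)benzaldehyde
Product: 6 2,4,6-trimethoxy-3-(2,4,6-trimethoxyphenyl)phenol, via aryl formate 5 (not isolated)
Conditions: mCPBA (1.2 equiv), CH2Cl2, 0 °C to rt; then K2CO3 (cat.), MeOH, rt
Reagents that add atoms: meta-chloroperoxybenzoic acid, OOC(=O)c1cccc(Cl)c1
Why: Baeyer–Villiger oxidation of an electron-rich benzaldehyde (Dakin-type); in the Criegee adduct the trioxygenated aryl group migrates in preference to hydrogen to give formate 5, which base-catalysed methanolysis cleaves to the phenol without touching the methyl ethers.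

**Step 4**
Reactants: 7 3-methoxyphenol; 8 1-bromo-3-iodobenzene
Product: 9 1-bromo-3-(3-methoxyphenoxy)benzene
Conditions: CuI (10 mol%), N,N-dimethylglycine hydrochloride (30 mol%), Cs2CO3 (2 equiv), 1,4-dioxane, 90 °C
Reagents that add atoms: none
Why: Ullmann-type C–O coupling under Ma conditions; the monovalent copper phenoxide engages the C–I bond of 8 far faster than the C–Br bond at this temperature, so the bromide should be kept for step 5.

**Step 5**
Reactants: 6 2,4,6-trimethoxy-3-(2,4,6-trimethoxyphenyl)phenol; 9 1-bromo-3-(3-methoxyphenoxy)benzene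
Product: 10 1-[3-(3-methoxyphenoxy)phenoxy]-2,4,6-trimethoxy-3-(2,4,6-trimethoxyphenyl)benzene
Conditions: 9 (1.3 equiv), CuI (10 mol%), picolinic acid (20 mol%), K3PO4 (2 equiv), DMSO, 100 °C, Ar
Reagents that add atoms: none
Why: Ullmann-type C–O coupling with the picolinic acid-ligated copper system used for ortho,ortho-disubstituted phenols; the phenoxide of 6 is flanked only by two small methoxy groups, the aryl bromide 9 is unhindered, and the methyl ethers and the biaryl are inert.

**Step 6**
Reactants: 10 1-[3-(3-methoxyphenoxy)phenoxy]-2,4,6-trimethoxy-3-(2,4,6-trimethoxyphenyl)benzene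
Product: 12 3-{3-hydroxy-5-[2,4,6-trimethoxy-3-(2,4,6-trimethoxyphenyl)phenoxy]phenoxy}-5-methoxyphenol, via bis(pinacolboronate) 11 (not isolated)
Conditions: [Ir(OMe)(cod)]2 (3 mol%), 4,4'-di-tert-butyl-2,2'-bipyridine (6 mol%), B2pin2 (3 equiv), THF, 80 °C; then 30% aq. H2O2, aq. NaOH, 0 °C to rt
Reagents that add atoms: hydrogen peroxide, OO; bis(pinacolato)diboron, CC1(C)OB(OC1(C)C)B1OC(C)(C)C(C)(C)O1 (its boron and pinacolate are carried only by 11)
Why: [Ir(OMe)(cod)]2, the bipyridine and B2pin2 form a trivalent iridium tris(boryl) complex that cleaves an aromatic C–H bond by oxidative addition (or σ-bond metathesis) and releases the aryl boronate by C–B reductive elimination; two such events give 11, and alkaline hydrogen peroxide then shifts each aryl group from boron to oxygen with retention of position. The closest known reaction type is the iridium-catalysed meta C–H borylation of 1,3-disubstituted arenes with one-pot oxidation to 3,5-disubstituted phenols. No ring closes and no stereocentre forms; the step makes the two C5–O bonds of rings A and B by way of two C–B bonds. The selectivity needed is site selectivity among eleven aromatic C–H bonds, and it is steric: the crowded tris(boryl) complex does not insert next to a substituent, C2, C4 and C6 of rings A and B each have an oxygen substituent on the neighbouring carbon, and C3–H of ring C and C3–H and C5–H of ring D each lie between two methoxy groups, so only C5–H of ring A and C5–H of ring B remain. An excess of B2pin2 should carry both rings to full conversion, and aryl methyl ethers and diaryl ethers neither bind nor deactivate the catalyst.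

**Step 7**
Reactants: 12 3-{3-hydroxy-5-[2,4,6-trimethoxy-3-(2,4,6-trimethoxyphenyl)phenoxy]phenoxy}-5-methoxyphenol
Product: 13 3-[3-(3,5-dihydroxyphenoxy)-5-hydroxyphenoxy]biphenyl-2,2',4,4',6,6'-hexol
Conditions: BBr3 (15 equiv), CH2Cl2, −78 °C to rt; then H2O, 0 °C
Reagents that add atoms: none
Why: Lewis acid-mediated aryl methyl ether cleavage; BBr3 binds each methoxy oxygen and bromide attacks the methyl carbon in an SN2 step, a path closed to the two diaryl ether links and the biaryl bond, and hydrolysis of the aryl borates should free the nine phenols.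

**Compound list**
1 | 2,4,6-trimethoxybenzaldehyde | COc1cc(OC)c(C=O)c(OC)c1 | starting material
2 | 3-bromo-2,4,6-trimethoxybenzaldehyde | COc1cc(OC)c(C=O)c(OC)c1Br | intermediate
3 | (2,4,6-trimethoxyphenyl)boronic acid | COc1cc(OC)c(B(O)O)c(OC)c1 | starting material
4 | 2,4,6-trimethoxy-3-(2,4,6-trimethoxyphenyl)benzaldehyde | COc1cc(OC)c(-c2c(OC)cc(OC)c(C=O)c2OC)c(OC)c1 | intermediate
5 | 2,4,6-trimethoxy-3-(2,4,6-trimethoxyphenyl)phenyl formate | COc1cc(OC)c(-c2c(OC)cc(OC)c(OC=O)c2OC)c(OC)c1 | intermediate
6 | 2,4,6-trimethoxy-3-(2,4,6-trimethoxyphenyl)phenol | COc1cc(OC)c(-c2c(OC)cc(OC)c(O)c2OC)c(OC)c1 | intermediate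
7 | 3-methoxyphenol | COc1cccc(O)c1 | starting material
8 | 1-bromo-3-iodobenzene | Brc1cccc(I)c1 | starting material
9 | 1-bromo-3-(3-methoxyphenoxy)benzene | COc1cccc(Oc2cccc(Br)c2)c1 | intermediate
10 | 1-[3-(3-methoxyphenoxy)phenoxy]-2,4,6-trimethoxy-3-(2,4,6-trimethoxyphenyl)benzene | COc1cccc(Oc2cccc(Oc3c(OC)cc(OC)c(-c4c(OC)cc(OC)cc4OC)c3OC)c2)c1 | intermediate
11 | bis(pinacolboronate) of 10 carrying 4,4,5,5-tetramethyl-1,3,2-dioxaborolan-2-yl groups at C5 of ring A and C5 of ring B | COc1cc(B2OC(C)(C)C(C)(C)O2)cc(Oc2cc(B3OC(C)(C)C(C)(C)O3)cc(Oc3c(OC)cc(OC)c(-c4c(OC)cc(OC)cc4OC)c3OC)c2)c1 | intermediate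
12 | 3-{3-hydroxy-5-[2,4,6-trimethoxy-3-(2,4,6-trimethoxyphenyl)phenoxy]phenoxy}-5-methoxyphenol | COc1cc(O)cc(Oc2cc(O)cc(Oc3c(OC)cc(OC)c(-c4c(OC)cc(OC)cc4OC)c3OC)c2)c1 | intermediate
13 | 3-[3-(3,5-dihydroxyphenoxy)-5-hydroxyphenoxy]biphenyl-2,2',4,4',6,6'-hexol | Oc1cc(O)cc(Oc2cc(O)cc(Oc3c(O)cc(O)c(-c4c(O)cc(O)cc4O)c3O)c2)c1 | target

**Step count**
Total steps: 7. Longest linear sequence: 6 steps (steps 1, 2, 3, 5, 6 and 7, from 1 to 13); step 4 is the side branch.

**Steps most likely to fail**

Step 2. Protodeboronation of 3 may outrun a slow transmetalation at the doubly ortho-substituted arylpalladium bromide, so that the coupling stalls. The fallback sets out from 2 and replaces the boron nucleophile by a zinc one. 1,3,5-Trimethoxybenzene F1 would be deprotonated with n-BuLi in THF to (2,4,6-trimethoxyphenyl)lithium F2, and ZnCl2 would convert this into (2,4,6-trimethoxyphenyl)zinc chloride F3. Negishi coupling of F3 with 2 (Pd2(dba)3, RuPhos, THF, 65 °C) should then give 4, where the route resumes. The arylzinc cannot lose its metal to water under anhydrous conditions and is expected to leave the hindered, electron-rich aldehyde alone.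

Step 5. C–O bond formation at the phenoxide oxygen between two methoxy groups may be slow, and oxidative decay of the electron-rich phenoxide at 100 °C may take over. The fallback sets out from 9 and turns the coupling into an oxidative one at room temperature. Bromine–lithium exchange (n-BuLi, THF, −78 °C) would give [3-(3-methoxyphenoxy)phenyl]lithium F4, and B(OiPr)3 would trap it as lithium [3-(3-methoxyphenoxy)phenyl]tri(propan-2-yloxy)borate F5. Aqueous HCl would release [3-(3-methoxyphenoxy)phenyl]boronic acid F6. Chan–Evans–Lam coupling of F6 with 6 (Cu(OAc)2, pyridine, 4 Å molecular sieves, CH2Cl2, O2, rt) should give 10, where the route resumes.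

Step 6. Borylation may stay incomplete on one of the two rings, or a small share may occur next to the ring A methoxy group, which would give phenol mixtures that are hard to separate. The fallback sets out from 6 and brings the two oxygens in with the building blocks. 3,5-Dimethoxyphenol F7 and an excess of 1,3-dibromo-5-methoxybenzene F8 (CuI, N,N-dimethylglycine hydrochloride, Cs2CO3, 1,4-dioxane, 100 °C) would give 1-bromo-3-(3,5-dimethoxyphenoxy)-5-methoxybenzene F9. Ullmann coupling of F9 with 6 under the conditions of step 5 would give 1-[3-(3,5-dimethoxyphenoxy)-5-methoxyphenoxy]-2,4,6-trimethoxy-3-(2,4,6-trimethoxyphenyl)benzene F10. BBr3 in CH2Cl2 would cleave its nine methyl ethers and deliver 13 directly, so the fallback comes back to the route at 13.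

**Further compounds**
F1 | step 2 | 1,3,5-trimethoxybenzene | COc1cc(OC)cc(OC)c1
F2 | step 2 | (2,4,6-trimethoxyphenyl)lithium | [Li]c1c(OC)cc(OC)cc1OC
F3 | step 2 | (2,4,6-trimethoxyphenyl)zinc chloride | Cl[Zn]c1c(OC)cc(OC)cc1OC
F4 | step 5 | [3-(3-methoxyphenoxy)phenyl]lithium | [Li]c1cccc(Oc2cccc(OC)c2)c1
F5 | step 5 | lithium [3-(3-methoxyphenoxy)phenyl]tri(propan-2-yloxy)borate | [Li+].COc1cccc(Oc2cccc([B-](OC(C)C)(OC(C)C)OC(C)C)c2)c1
F6 | step 5 | [3-(3-methoxyphenoxy)phenyl]boronic acid | COc1cccc(Oc2cccc(B(O)O)c2)c1
F7 | step 6 | 3,5-dimethoxyphenol | COc1cc(O)cc(OC)c1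
F8 | step 6 | 1,3-dibromo-5-methoxybenzene | COc1cc(Br)cc(Br)c1
F9 | step 6 | 1-bromo-3-(3,5-dimethoxyphenoxy)-5-methoxybenzene | COc1cc(OC)cc(Oc2cc(Br)cc(OC)c2)c1
F10 | step 6 | 1-[3-(3,5-dimethoxyphenoxy)-5-methoxyphenoxy]-2,4,6-trimethoxy-3-(2,4,6-trimethoxyphenyl)benzene | COc1cc(OC)cc(Oc2cc(OC)cc(Oc3c(OC)cc(OC)c(-c4c(OC)cc(OC)cc4OC)c3OC)c2)c1
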